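**Plan**

- The retrosynthesis cuts all three aryl–C5 bonds at once: C6–CMe2 on ring A, and C3′–CH2 and C2′–CH2 on ring B. This leaves tris-ether **12** (7-O-prenyl, 5′-O-prenyl, 4′-O-1,1-dimethylallyl), a constitutional isomer (C30H38O4) of the target.
- Enabling feature: each C5 group sits ortho (C6 to O7, C3′ to O4′) or para (C2′ to O5′) to a phenolic oxygen. Its orientation (1,1-dimethylallyl at C6, prenyl at C3′ and C2′) is what one [3,3] shift (ortho) or two (para, relayed through C6′) deliver from those ethers. C6′ and C8, each flanked on both sides, should not retain a quaternary group.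
- The pyran ring is then cut at O1–C2 (Mitsunobu) and C3–C4 (Claisen–Schmidt), giving ring-A aldehyde **3** and ring-B ketone **8**.
- Forward: etherified halves **3** and **8** → chalcone **9** → (R)-carbinol **11** → pyran ring closed (**12**) → one thermal isomerisation to the target, with no protecting group to remove.
- Stereochemistry: C2 comes from catalyst-controlled Ru/(R,R)-TsDPEN transfer hydrogenation, giving the (R)-alcohol. The Mitsunobu closure inverts it to (2S), and it is a spectator in the key step.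

Key step: step 8

Remark: the SMILES descriptor is read as (2S). Flavan numbering of the target is used throughout (ring A: O1, C6, O7, C8; ring B: C1′ on C2, prenyl on C2′ and C3′, OH on C4′ and C5′). Prenyl = 3-methylbut-2-enyl; 1,1-dimethylallyl = 2-methylbut-3-en-2-yl.

**Route**

Step 1
Reactants: 1 2,4-dihydroxybenzaldehyde; 2 prenyl bromide (1-bromo-3-methylbut-2-ene)
Product: 3 2-hydroxy-4-(3-methylbut-2-enyloxy)benzaldehyde
Conditions: K2CO3 (1.0 equiv), acetone, rt
Reagents that add atoms: none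
Why: Williamson etherification, in which the 2-OH is held in a hydrogen bond to the formyl group and is the less acidic, so one equivalent of mild base should alkylate only the 4-OH at the primary allylic bromide.

Step 2
Reactants: 4 1-(3,4-dihydroxyphenyl)ethanone; 5 3-chloro-3-methylbut-1-yne
Product: 6 1-[3-hydroxy-4-(2-methylbut-3-yn-2-yloxy)phenyl]ethanone
Conditions: CuCl2·2H2O (1 mol%), DBU (1.1 equiv), MeCN, −5 to 0 °C, Ar
Reagents that add atoms: none
Why: Copper-catalysed etherification of a phenol with a tertiary propargylic chloride, in which one equivalent of base forms the phenoxide of the more acidic 4-OH (para to the acetyl group), which should be the oxygen that is alkylated.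

Step 3
Reactants: 6 1-[3-hydroxy-4-(2-methylbut-3-yn-2-yloxy)phenyl]ethanone; 2 prenyl bromide
Product: 7 1-[3-(3-methylbut-2-enyloxy)-4-(2-methylbut-3-yn-2-yloxy)phenyl]ethanone
Conditions: K2CO3 (1.5 equiv), acetone, 45 °C
Reagents that add atoms: none
Why: Williamson etherification of the single remaining phenol; the tertiary propargyl aryl ether is inert to carbonate at this temperature.

Step 4
Reactants: 7 1-[3-(3-methylbut-2-enyloxy)-4-(2-methylbut-3-yn-2-yloxy)phenyl]ethanone
Product: 8 1-[4-(2-methylbut-3-en-2-yloxy)-3-(3-methylbut-2-enyloxy)phenyl]ethanone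
Conditions: H2 (1 atm), Lindlar catalyst, quinoline, EtOAc, rt, stopped after 1 equiv H2
Reagents that add atoms: none
Why: Lindlar semi-hydrogenation, in which the terminal alkyne is reduced far faster than the trisubstituted prenyl olefin or the aryl ketone; this is the standard way to 1,1-dimethylallyl aryl ethers.

Step 5
Reactants: 3 2-hydroxy-4-(3-methylbut-2-enyloxy)benzaldehyde; 8 1-[4-(2-methylbut-3-en-2-yloxy)-3-(3-methylbut-2-enyloxy)phenyl]ethanone
Product: 9 (E)-3-[2-hydroxy-4-(3-methylbut-2-enyloxy)phenyl]-1-[4-(2-methylbut-3-en-2-yloxy)-3-(3-methylbut-2-enyloxy)phenyl]prop-2-en-1-one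
Conditions: KOH (50% aq., 5 equiv), EtOH, rt, Ar, dark; then AcOH to pH 6
Reagents that add atoms: none
Why: Claisen–Schmidt condensation (enolate addition, then E1cB loss of water to the E-enone), which tolerates an unprotected salicylaldehyde and leaves all three allylic ethers untouched; the buffered work-up avoids flavylium formation.

Step 6
Reactants: 9 (E)-3-[2-hydroxy-4-(3-methylbut-2-enyloxy)phenyl]-1-[4-(2-methylbut-3-en-2-yloxy)-3-(3-methylbut-2-enyloxy)phenyl]prop-2-en-1-one
Product: 11 (1R)-3-[2-hydroxy-4-(3-methylbut-2-enyloxy)phenyl]-1-[4-(2-methylbut-3-en-2-yloxy)-3-(3-methylbut-2-enyloxy)phenyl]propan-1-ol, via saturated ketone 10 (not isolated)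
Conditions: RuCl[(R,R)-TsDPEN](p-cymene) (2 mol%), HCO2Na (10 equiv), H2O/MeOH 1:1, 40 °C
Reagents that add atoms: none
Why: Tandem Noyori–Ikariya transfer hydrogenation, in which Ru–H first adds 1,4 to the enone (10) and then reduces the aryl ketone through the CH/π-organised outer-sphere transition state, so the (R,R)-ligand should set the (R)-carbinol under catalyst control while the isolated olefins, which this mechanism does not address, remain.

Step 7
Reactants: 11 (1R)-3-[2-hydroxy-4-(3-methylbut-2-enyloxy)phenyl]-1-[4-(2-methylbut-3-en-2-yloxy)-3-(3-methylbut-2-enyloxy)phenyl]propan-1-ol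
Product: 12 (2S)-7-(3-methylbut-2-enyloxy)-2-[4-(2-methylbut-3-en-2-yloxy)-3-(3-methylbut-2-enyloxy)phenyl]chromane
Conditions: PPh3 (1.5 equiv), DIAD (1.5 equiv), THF (0.02 M), 0 °C
Reagents that add atoms: none
Why: Mitsunobu cycloetherification, in which the phenol oxygen displaces the alkoxyphosphonium group intramolecularly (6-exo-tet, SN2) with inversion, turning the (R)-carbinol into (S)-C2; the low temperature and the bulky, weakly donating tert-alkoxy group para to the carbinol should keep the displacement from ionising.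

Step 8
Reactants: 12 (2S)-7-(3-methylbut-2-enyloxy)-2-[4-(2-methylbut-3-en-2-yloxy)-3-(3-methylbut-2-enyloxy)phenyl]chromane
Product: 18 Kazinol E, via mono-Claisen phenol 13 (not isolated), via ring-B ortho-dienone 14 (not isolated), via ring-B para-dienone 15 (not isolated), via catechol prenyl ether 16 (not isolated), via ring-A ortho-dienone 17 (not isolated)
Conditions: PhNEt2 (degassed, 0.05 M), Ar, sealed tube, 130 °C (1 h), then 190 °C (2–3 h)
Reagents that add atoms: none
Why: Three aromatic sigmatropic events of known type should run in one flask: at 130 °C the tertiary ether on O4′ undergoes ortho-Claisen rearrangement to C3′, its only open ortho carbon, and delivers the normal prenyl group by allyl inversion (13); at 190 °C the O5′-prenyl ether shifts [3,3] to C6′ to give ortho-dienone 14, whose quaternary carbon is wedged between the chromanyl-bearing C1′ and the carbonyl, so a Cope shift to C2′ (para-dienone 15, prenyl again in the normal sense) should outrun enolisation before tautomerisation to catechol 16; the O7-prenyl ether shifts once to C6, and dienone 17 enolises there because the para carbon C4a is blocked, which leaves the group as 1,1-dimethylallyl. The closest known reaction types are the thermal Claisen rearrangement of aryl prenyl and aryl 1,1-dimethylallyl ethers in N,N-dialkylanilines and the tandem Claisen–Cope (para-Claisen) relay of aryl prenyl ethers whose ortho carbon is flanked on both sides, as in 5-O-prenyl flavonoids. No ring is closed and no stereocentre is made: C2 is not involved under these base-buffered, non-ionising conditions, and the sp3 carbons of 14, 15 and 17 are erased on enolisation. Three selectivities are needed: C3′ for the first shift (O5′ occupies the other ortho carbon), para over ortho on ring B (1,2,3-congestion at C6′), and C6 over C8 on ring A (C8 lies between O1 and O7, whereas C6 is para to O1 and has only H-5 beside it). The amine solvent buffers the phenols as they appear, which should suppress acid-catalysed cyclisation of the o-prenylphenols and cleavage of the tertiary ether.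

**Compound list**

1 | 2,4-dihydroxybenzaldehyde | O=Cc1ccc(O)cc1O | starting material
2 | prenyl bromide (1-bromo-3-methylbut-2-ene) | CC(C)=CCBr | starting material
3 | 2-hydroxy-4-(3-methylbut-2-enyloxy)benzaldehyde | CC(C)=CCOc1ccc(C=O)c(O)c1 | intermediate
4 | 1-(3,4-dihydroxyphenyl)ethanone | CC(=O)c1ccc(O)c(O)c1 | starting material
5 | 3-chloro-3-methylbut-1-yne | C#CC(C)(C)Cl | starting material
6 | 1-[3-hydroxy-4-(2-methylbut-3-yn-2-yloxy)phenyl]ethanone | CC(=O)c1ccc(OC(C)(C)C#C)c(O)c1 | intermediate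
7 | 1-[3-(3-methylbut-2-enyloxy)-4-(2-methylbut-3-yn-2-yloxy)phenyl]ethanone | CC(=O)c1ccc(OC(C)(C)C#C)c(OCC=C(C)C)c1 | intermediate
8 | 1-[4-(2-methylbut-3-en-2-yloxy)-3-(3-methylbut-2-enyloxy)phenyl]ethanone | CC(=O)c1ccc(OC(C)(C)C=C)c(OCC=C(C)C)c1 | intermediate
9 | (E)-3-[2-hydroxy-4-(3-methylbut-2-enyloxy)phenyl]-1-[4-(2-methylbut-3-en-2-yloxy)-3-(3-methylbut-2-enyloxy)phenyl]prop-2-en-1-one | CC(C)=CCOc1ccc(/C=C/C(=O)c2ccc(OC(C)(C)C=C)c(OCC=C(C)C)c2)c(O)c1 | intermediate
10 | 3-[2-hydroxy-4-(3-methylbut-2-enyloxy)phenyl]-1-[4-(2-methylbut-3-en-2-yloxy)-3-(3-methylbut-2-enyloxy)phenyl]propan-1-one | CC(C)=CCOc1ccc(CCC(=O)c2ccc(OC(C)(C)C=C)c(OCC=C(C)C)c2)c(O)c1 | intermediate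
11 | (1R)-3-[2-hydroxy-4-(3-methylbut-2-enyloxy)phenyl]-1-[4-(2-methylbut-3-en-2-yloxy)-3-(3-methylbut-2-enyloxy)phenyl]propan-1-ol | CC(C)=CCOc1ccc(CC[C@@H](O)c2ccc(OC(C)(C)C=C)c(OCC=C(C)C)c2)c(O)c1 | intermediate
12 | (2S)-7-(3-methylbut-2-enyloxy)-2-[4-(2-methylbut-3-en-2-yloxy)-3-(3-methylbut-2-enyloxy)phenyl]chromane | CC(C)=CCOc1ccc2c(c1)O[C@H](c1ccc(OC(C)(C)C=C)c(OCC=C(C)C)c1)CC2 | intermediate
13 | (2S)-2-[4-hydroxy-3-(3-methylbut-2-enyl)-5-(3-methylbut-2-enyloxy)phenyl]-7-(3-methylbut-2-enyloxy)chromane | CC(C)=CCOc1ccc2c(c1)O[C@H](c1cc(CC=C(C)C)c(O)c(OCC=C(C)C)c1)CC2 | intermediate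
14 | 2-hydroxy-3-(3-methylbut-2-enyl)-6-(2-methylbut-3-en-2-yl)-5-[(2S)-7-(3-methylbut-2-enyloxy)chroman-2-yl]cyclohexa-2,4-dien-1-one (ring-B ortho-dienone, C6′ epimers) | CC(C)=CCOc1ccc2c(c1)O[C@H](C1=CC(CC=C(C)C)=C(O)C(=O)C1C(C)(C)C=C)CC2 | intermediate
15 | 2-hydroxy-3,4-bis(3-methylbut-2-enyl)-5-[(2S)-7-(3-methylbut-2-enyloxy)chroman-2-yl]cyclohexa-2,5-dien-1-one (ring-B para-dienone, C2′ epimers) | CC(C)=CCOc1ccc2c(c1)O[C@H](C1=CC(=O)C(O)=C(CC=C(C)C)C1CC=C(C)C)CC2 | intermediate
16 | (2S)-2-[4,5-dihydroxy-2,3-bis(3-methylbut-2-enyl)phenyl]-7-(3-methylbut-2-enyloxy)chromane | CC(C)=CCOc1ccc2c(c1)O[C@H](c1cc(O)c(O)c(CC=C(C)C)c1CC=C(C)C)CC2 | intermediate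
17 | (2S)-2-[4,5-dihydroxy-2,3-bis(3-methylbut-2-enyl)phenyl]-6-(2-methylbut-3-en-2-yl)-2,3,4,6-tetrahydrochromen-7-one (ring-A ortho-dienone, C6 epimers) | O=C1C=C2O[C@H](c3cc(O)c(O)c(CC=C(C)C)c3CC=C(C)C)CCC2=CC1C(C)(C)C=C | intermediate
18 | Kazinol E, (2S)-2-[4,5-dihydroxy-2,3-bis(3-methylbut-2-enyl)phenyl]-6-(2-methylbut-3-en-2-yl)chroman-7-ol | C=CC(C)(C)c1cc2c(cc1O)O[C@H](c1cc(O)c(O)c(CC=C(C)C)c1CC=C(C)C)CC2 | target

**Step count and risks**

Total step count: 8. Longest linear sequence: 7 steps (steps 2–8, from 4).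

Steps most likely to fail:

1. Step 8. The ring-B ortho-dienone 14 may enolise before the Cope shift, leaving a 1,1-dimethylallyl group at C6′ instead of a prenyl group at C2′. Part of the ring-A group may go to C8, and on long heating the 6-(1,1-dimethylallyl)phenol may drift by abnormal Claisen rearrangement or lose isoprene.
Fallback (sets out from 6, returns at 18): this keeps the two ortho-Claisen shifts and brings the C2′ prenyl group in by cross-coupling. The free hydroxyl of 6 would be capped with MOMCl and i-Pr2NEt in CH2Cl2 to give 1-[3-(methoxymethoxy)-4-(2-methylbut-3-yn-2-yloxy)phenyl]ethanone F1. NBS in MeCN should then brominate para to the MOM ether, at the carbon that becomes C2′, to give 1-[2-bromo-5-(methoxymethoxy)-4-(2-methylbut-3-yn-2-yloxy)phenyl]ethanone F2. Stille coupling with tributyl(3-methylbut-2-enyl)stannane (Pd2(dba)3, tri(2-furyl)phosphine, CsF, DMF, 80 °C) should give 1-[5-(methoxymethoxy)-2-(3-methylbut-2-enyl)-4-(2-methylbut-3-yn-2-yloxy)phenyl]ethanone F3. Lindlar semi-hydrogenation as in step 4 should give 1-[5-(methoxymethoxy)-2-(3-methylbut-2-enyl)-4-(2-methylbut-3-en-2-yloxy)phenyl]ethanone F4. Condensation with 3 as in step 5 should give (E)-3-[2-hydroxy-4-(3-methylbut-2-enyloxy)phenyl]-1-[5-(methoxymethoxy)-2-(3-methylbut-2-enyl)-4-(2-methylbut-3-en-2-yloxy)phenyl]prop-2-en-1-one F5. Transfer hydrogenation as in step 6 should give (1R)-3-[2-hydroxy-4-(3-methylbut-2-enyloxy)phenyl]-1-[5-(methoxymethoxy)-2-(3-methylbut-2-enyl)-4-(2-methylbut-3-en-2-yloxy)phenyl]propan-1-ol F6. Mitsunobu closure as in step 7 should give (2S)-2-[5-(methoxymethoxy)-2-(3-methylbut-2-enyl)-4-(2-methylbut-3-en-2-yloxy)phenyl]-7-(3-methylbut-2-enyloxy)chromane F7. Heating F7 in PhNEt2 (130 °C, then 190 °C) leaves only the O4′→C3′ and O7→C6 ortho shifts and should give (2S)-2-[4-hydroxy-5-(methoxymethoxy)-2,3-bis(3-methylbut-2-enyl)phenyl]-6-(2-methylbut-3-en-2-yl)chroman-7-ol F8. Removal of the MOM group with ZnBr2 and n-PrSH in CH2Cl2 at 0 °C returns 18.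

2. Step 2. The two catechol hydroxyls may be discriminated poorly, so that O3 or both oxygens are etherified.
Fallback (sets out from 4, returns at 7): the site is chosen with a primary halide under bicarbonate conditions, and the tertiary ether is made afterwards on a mono-phenol. Allyl bromide with NaHCO3 and NaI in DMF at 40 °C should alkylate the more acidic 4-OH to give 1-[4-(allyloxy)-3-hydroxyphenyl]ethanone F9. Prenyl bromide 2 with K2CO3 in acetone then gives 1-[4-(allyloxy)-3-(3-methylbut-2-enyloxy)phenyl]ethanone F10. Pd(PPh3)4 (cat.) with morpholine in THF at rt should cleave the unsubstituted allyl ether much faster than the prenyl ether and give 1-[4-hydroxy-3-(3-methylbut-2-enyloxy)phenyl]ethanone F11. Etherification of F11 with 5 under the conditions of step 2 returns 7.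

3. Step 6. The reduction may stall at ketone 10 (electron-rich aryl ketone), the enone may be deactivated by the conjugated phenoxide so that 1,2-reduction to the allylic alcohol competes, and the free phenol may inhibit the catalyst.
Fallback (sets out from 9, returns at 11): the two reductions are separated and done with different hydride sources. Conjugate reduction of 9 with catalytic Stryker reagent, PMHS and t-BuOH in toluene at rt should give 10, which is isolated. Reduction of 10 with (S)-Me-CBS oxazaborolidine (20 mol%) and catecholborane (2.5 equiv) in toluene at −78 °C should give 11 with the (R)-configuration under reagent control, without hydroboration of the olefins. No new compound arises.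

**Further compounds**

F1 | step 8 | 1-[3-(methoxymethoxy)-4-(2-methylbut-3-yn-2-yloxy)phenyl]ethanone | CC(=O)c1ccc(OC(C)(C)C#C)c(OCOC)c1
F2 | step 8 | 1-[2-bromo-5-(methoxymethoxy)-4-(2-methylbut-3-yn-2-yloxy)phenyl]ethanone | CC(=O)c1cc(OCOC)c(OC(C)(C)C#C)cc1Br
F3 | step 8 | 1-[5-(methoxymethoxy)-2-(3-methylbut-2-enyl)-4-(2-methylbut-3-yn-2-yloxy)phenyl]ethanone | CC(=O)c1cc(OCOC)c(OC(C)(C)C#C)cc1CC=C(C)C
F4 | step 8 | 1-[5-(methoxymethoxy)-2-(3-methylbut-2-enyl)-4-(2-methylbut-3-en-2-yloxy)phenyl]ethanone | CC(=O)c1cc(OCOC)c(OC(C)(C)C=C)cc1CC=C(C)C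
F5 | step 8 | (E)-3-[2-hydroxy-4-(3-methylbut-2-enyloxy)phenyl]-1-[5-(methoxymethoxy)-2-(3-methylbut-2-enyl)-4-(2-methylbut-3-en-2-yloxy)phenyl]prop-2-en-1-one | CC(C)=CCOc1ccc(/C=C/C(=O)c2cc(OCOC)c(OC(C)(C)C=C)cc2CC=C(C)C)c(O)c1
F6 | step 8 | (1R)-3-[2-hydroxy-4-(3-methylbut-2-enyloxy)phenyl]-1-[5-(methoxymethoxy)-2-(3-methylbut-2-enyl)-4-(2-methylbut-3-en-2-yloxy)phenyl]propan-1-ol | CC(C)=CCOc1ccc(CC[C@@H](O)c2cc(OCOC)c(OC(C)(C)C=C)cc2CC=C(C)C)c(O)c1
F7 | step 8 | (2S)-2-[5-(methoxymethoxy)-2-(3-methylbut-2-enyl)-4-(2-methylbut-3-en-2-yloxy)phenyl]-7-(3-methylbut-2-enyloxy)chromane | CC(C)=CCOc1ccc2c(c1)O[C@H](c1cc(OCOC)c(OC(C)(C)C=C)cc1CC=C(C)C)CC2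
F8 | step 8 | (2S)-2-[4-hydroxy-5-(methoxymethoxy)-2,3-bis(3-methylbut-2-enyl)phenyl]-6-(2-methylbut-3-en-2-yl)chroman-7-ol | C=CC(C)(C)c1cc2c(cc1O)O[C@H](c1cc(OCOC)c(O)c(CC=C(C)C)c1CC=C(C)C)CC2
F9 | step 2 | 1-[4-(allyloxy)-3-hydroxyphenyl]ethanone | CC(=O)c1ccc(OCC=C)c(O)c1
F10 | step 2 | 1-[4-(allyloxy)-3-(3-methylbut-2-enyloxy)phenyl]ethanone | CC(=O)c1ccc(OCC=C)c(OCC=C(C)C)c1
F11 | step 2 | 1-[4-hydroxy-3-(3-methylbut-2-enyloxy)phenyl]ethanone | CC(=O)c1ccc(O)c(OCC=C(C)C)c1
F0 | step 6 | none | none
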